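## Retrosynthetic overview

- The oxirane is installed last, on the ring alkene remote from the quaternary carbon and anti to the side chain (step 17). The β-hydroxy ketone is cut at its CH(OH)–CH(CH3) bond (reagent-controlled syn-aldol of pentan-3-one with enal 26, step 16), and 26 is traced to methyl ketone 23.
- Enabling feature: without the oxirane oxygen the carbocycle is a cyclohexa-1,3-diene. Its CH3–C=CH–C(CH3)=CH diene is closed by two adjacent sp3 carbons: the quaternary carbon bearing methyl and the pyranone ring, and the CH bearing the side chain. Such a 5,6-disubstituted cyclohexa-1,3-diene is the retron of a 2-pyranone/alkene [4+2] cycloaddition with loss of CO2.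
- Key disconnection: both bonds joining the sp3 pair to the diene termini are made at once from Z-enoyl sultam 15 (which carries the 4-pyranone) and 3,5-dimethyl-2H-pyran-2-one 19. The Z geometry sets the cis relation; the sultam sets the absolute configuration.
- 15 comes from 2,6-dimethoxy-3,5-dimethyl-4H-pyran-4-one 3 by addition–elimination of a Z-vinyllithium; 19 comes from a Z-selective olefination and lactonisation.
- Ring order: 4-pyranone (step 2), 2-pyranone (step 10, temporary), carbocycle through a bridged lactone (step 11), oxirane (step 17).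

Key step: step 11

Remark: the enantiomer of the sultam in the thermal step 11 is chosen so that the (1S,6R)-cyclohexadiene is formed. Elsewhere the facial senses of the two chiral controllers are assigned from the accepted models (diene on the Cα-si face of the chelated (2S)-sultam enoyl unit in the EtAlCl2 fallback; Re-face attack on the aldehyde by the Z-enol borinate with isopinocampheyl groups from (−)-α-pinene); both controllers are available as antipodes.

## Route

Step 1
Reactants: 1 dimethyl 3-oxopentanedioate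
Product: 2 dimethyl 2,4-dimethyl-3-oxopentanedioate (mixture of diastereomers)
Conditions: MeI (2.1 equiv), K2CO3, acetone, reflux
Reagents that add atoms: iodomethane, CI
Why: Enolate C-alkylation of each doubly activated methylene installs the two ring methyl groups of the later 4-pyranone, and the stereocentres formed are lost in step 2.

Step 2
Reactants: 2 dimethyl 2,4-dimethyl-3-oxopentanedioate
Product: 3 2,6-dimethoxy-3,5-dimethyl-4H-pyran-4-one
Conditions: fuming H2SO4 (20% SO3), 0 °C to rt; poured onto ice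
Reagents that add atoms: none
Why: Acid-mediated cyclodehydration of the bis-enol form (one enol oxygen attacks the other activated ester carbon, water is lost) closes the six-membered 4-pyranone ring with both methoxy groups retained.

Step 3
Reactants: 4 but-2-yn-1-ol
Product: 6 (Z)-3-iodobut-2-en-1-ol, via alkenylaluminate 5 (not isolated)
Conditions: NaAlH2(OCH2CH2OMe)2, Et2O, 0 °C to rt; then I2, THF, −78 to 0 °C
Reagents that add atoms: iodine, II
Why: Hydroxyl-directed trans-hydroalumination of the propargylic alcohol places aluminium on the distal alkyne carbon inside a five-membered alkoxyaluminate ring, and iodinolysis with retention gives the Z-iodide (iodine cis to CH2OH).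

Step 4
Reactants: 6 (Z)-3-iodobut-2-en-1-ol
Product: 7 tert-butyl{[(Z)-3-iodobut-2-en-1-yl]oxy}dimethylsilane
Conditions: TBSCl, imidazole, CH2Cl2, 0 °C to rt
Reagents that add atoms: tert-butyldimethylsilyl chloride, CC(C)(C)[Si](C)(C)Cl
Why: Standard silylation masks the hydroxyl so that iodine–lithium exchange can be run in the next step.

Step 5
Reactants: 7 tert-butyl{[(Z)-3-iodobut-2-en-1-yl]oxy}dimethylsilane and 3 2,6-dimethoxy-3,5-dimethyl-4H-pyran-4-one
Product: 9 2-[(Z)-4-(tert-butyldimethylsilyloxy)but-2-en-2-yl]-6-methoxy-3,5-dimethyl-4H-pyran-4-one, via vinyllithium 8 (not isolated)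
Conditions: t-BuLi (2.0 equiv), Et2O, −78 °C; then 3 (1.2 equiv), THF, −78 to −30 °C; aq NH4Cl
Reagents that add atoms: none
Why: Iodine–lithium exchange retains the alkene geometry, and conjugate addition of the vinyllithium to one of the two equivalent methoxy-bearing carbons of the vinylogous carbonate 3 followed by loss of methoxide (addition–elimination) gives the mono-alkenyl pyranone with the ring cis to the CH2O group.

Step 6
Reactants: 9 the silyl ether from step 5
Product: 10 2-[(Z)-4-hydroxybut-2-en-2-yl]-6-methoxy-3,5-dimethyl-4H-pyran-4-one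
Conditions: HF·pyridine, THF/pyridine, 0 °C
Reagents that add atoms: none
Why: Fluoride-induced cleavage of the primary silyl ether frees the allylic alcohol without touching the Z-alkene or the pyranone.

Step 7
Reactants: 10 the Z-allylic alcohol
Product: 12 (Z)-3-(6-methoxy-3,5-dimethyl-4-oxo-4H-pyran-2-yl)but-2-enoic acid, via Z-enal 11 (not isolated)
Conditions: Dess–Martin periodinane, NaHCO3, CH2Cl2, 0 °C; then crude 11, NaClO2, NaH2PO4, 2-methyl-2-butene, t-BuOH/H2O, 0 °C
Reagents that add atoms: sodium chlorite, [Na+].[O-]Cl=O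
Why: Buffered periodinane oxidation followed at once by Pinnick oxidation takes the allylic alcohol to the acid under near-neutral conditions that should not equilibrate the Z-alkene.

Step 8
Reactants: 12 the Z-acid and 13 bornane-10,2-sultam (enantiomer selected to give 21 in step 11)
Product: 15 N-[(Z)-3-(6-methoxy-3,5-dimethyl-4-oxo-4H-pyran-2-yl)but-2-enoyl]bornane-10,2-sultam, via acid chloride 14 (not isolated)
Conditions: 1-chloro-N,N,2-trimethylprop-1-en-1-amine, CH2Cl2, 0 °C; then 13, Et3N, DMAP (cat.), 0 °C to rt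
Reagents that add atoms: none
Why: Acid chloride formation under neutral conditions and N-acylation of the sultam attach the chiral controller and turn the trisubstituted alkene into an activated dienophile with the Z geometry kept.

Step 9
Reactants: 16 (E)-3-ethoxy-2-methylprop-2-enal and 17 ethyl 2-[bis(2,2,2-trifluoroethoxy)phosphoryl]propanoate
Product: 18 ethyl (2Z,4E)-5-ethoxy-2,4-dimethylpenta-2,4-dienoate
Conditions: KN(SiMe3)2, 18-crown-6, THF, −78 °C
Reagents that add atoms: none
Why: The Still–Gennari variant of the Horner–Wadsworth–Emmons olefination gives the kinetic Z-trisubstituted enoate (ester cis to the chain), which is the geometry needed for lactonisation, while the enol ether geometry is carried over.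

Step 10
Reactants: 18 the dienoate from step 9
Product: 19 3,5-dimethyl-2H-pyran-2-one
Conditions: p-TsOH·H2O (cat.), wet toluene, 90 °C
Reagents that add atoms: water, O
Why: Acid-catalysed hydrolysis of the enol ether unmasks the δ-aldehyde, whose dienol form lactonises onto the cis-disposed ester (six-membered ring closure with loss of ethanol) to give the 2-pyranone.

Step 11
Reactants: 15 the Z-enoyl sultam and 19 3,5-dimethyl-2H-pyran-2-one
Product: 21 N-{[(1S,6R)-6-(6-methoxy-3,5-dimethyl-4-oxo-4H-pyran-2-yl)-2,4,6-trimethylcyclohexa-2,4-dien-1-yl]carbonyl}bornane-10,2-sultam, via bridged lactone 20 (not isolated)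
Conditions: 19 (4 equiv), BHT (cat.), 1,2-dichlorobenzene, 150 °C, sealed tube
Reagents that add atoms: none
Why: Thermal normal-electron-demand [4+2] cycloaddition of the diene unit of 19 (ring carbons 3 to 6) to the activated alkene of 15 gives the 2-oxabicyclo[2.2.2]oct-7-en-3-one 20, which loses CO2 by retro-[4+2] at the same temperature to give the cyclohexa-1,3-diene. The closest known reaction type is the cycloaddition/decarboxylation of 2-pyranones with acrylate-type alkenes to 5,6-disubstituted cyclohexa-1,3-dienes, here with an N-enoyl sultam as dienophile. The carbocycle is closed by an intermolecular suprafacial [4+2] addition that forms both σ bonds, and the temporary lactone bridge is removed by cycloreversion, so the endo/exo outcome is irrelevant because both bridgeheads become sp2. The cis relation of pyranone ring and acyl group at the two new stereocentres (the quaternary carbon and the neighbouring CH) follows from the Z geometry of 15, and their absolute configuration from the appropriate sultam enantiomer, which should direct the diene to the Cα-si face of the enoyl unit. The step needs regio- and facial selectivity: the acyl-bearing alkene carbon should bond to the methyl-bearing C3 of 19 and the fully substituted alkene carbon to C6–H, as favoured by the ortho/para-directing 3- and 5-methyl groups of the diene and by avoiding a bond between two fully substituted carbons. A second cycloaddition to 21 is not expected, because its diene is trisubstituted at both alkenes and flanked by the quaternary carbon.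

Step 12
Reactants: 21 the cyclohexadienyl acyl sultam
Product: 22 (1S,6R)-N-methoxy-6-(6-methoxy-3,5-dimethyl-4-oxo-4H-pyran-2-yl)-N,2,4,6-tetramethylcyclohexa-2,4-diene-1-carboxamide
Conditions: Me3Al, MeONHMe·HCl, CH2Cl2, 0 to 40 °C
Reagents that add atoms: N,O-dimethylhydroxylamine hydrochloride, CNOC.Cl
Why: Aluminium amide transamidation of the activated N-acyl sultam gives the N-methoxy-N-methylamide and releases the recoverable auxiliary under non-basic conditions that should not enolise the ring CH.

Step 13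
Reactants: 22 the N-methoxy-N-methylamide
Product: 23 1-[(1S,6R)-6-(6-methoxy-3,5-dimethyl-4-oxo-4H-pyran-2-yl)-2,4,6-trimethylcyclohexa-2,4-dien-1-yl]ethan-1-one
Conditions: MeMgBr, THF, −20 to 0 °C
Reagents that add atoms: methylmagnesium bromide, C[Mg]Br
Why: Grignard addition stops at the chelated tetrahedral intermediate and gives the methyl ketone on work-up, the amide being more electrophilic than the doubly vinylogous carbonate of the pyranone.

Step 14
Reactants: 23 the methyl ketone
Product: 25 1-[(1S,6R)-6-(6-methoxy-3,5-dimethyl-4-oxo-4H-pyran-2-yl)-2,4,6-trimethylcyclohexa-2,4-dien-1-yl]ethenyl trifluoromethanesulfonate, via potassium enolate 24 (not isolated)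
Conditions: KN(SiMe3)2, THF, −78 °C; then PhNTf2, −78 to 0 °C
Reagents that add atoms: N-phenylbis(trifluoromethanesulfonimide), O=S(=O)(N(c1ccccc1)S(=O)(=O)C(F)(F)F)C(F)(F)F
Why: Kinetic deprotonation at the unhindered methyl group (the ring CH is shielded by the adjacent quaternary carbon) and O-sulfonylation give the terminal enol triflate, which already contains the exocyclic methylene.

Step 15
Reactants: 25 the enol triflate
Product: 26 2-[(1S,6R)-6-(6-methoxy-3,5-dimethyl-4-oxo-4H-pyran-2-yl)-2,4,6-trimethylcyclohexa-2,4-dien-1-yl]prop-2-enal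
Conditions: Pd(PPh3)4 (5 mol%), CO (1 atm), Bu3SnH (slow addition), LiCl, THF, 50 °C
Reagents that add atoms: carbon monoxide, [C-]#[O+]
Why: Palladium-catalysed reductive carbonylation (oxidative addition of the enol triflate to zerovalent palladium, CO insertion, hydride transfer from tin) converts the triflate into the α-substituted acrolein.

Step 16
Reactants: 26 the enal and 27 pentan-3-one
Product: 29 (4R,5R)-5-hydroxy-6-[(1R,6R)-6-(6-methoxy-3,5-dimethyl-4-oxo-4H-pyran-2-yl)-2,4,6-trimethylcyclohexa-2,4-dien-1-yl]-4-methylhept-6-en-3-one, via Z-enol borinate 28 (not isolated)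
Conditions: (+)-Ipc2BOTf [from (−)-α-pinene], i-Pr2NEt, 27, CH2Cl2, −78 °C; then 26, −78 to −20 °C; MeOH, pH 7 buffer, 30% H2O2, 0 °C
Reagents that add atoms: none
Why: In this boron-mediated aldol reaction the Z-enol borinate reacts through a chair Zimmerman–Traxler transition state to give the syn adduct, and the isopinocampheyl ligands should direct it to the Re face of the aldehyde, setting both side-chain stereocentres (4R,5R) under reagent control.

Step 17
Reactants: 29 the aldol adduct
Product: 30 CNP0233636.2, (4R,5R)-5-hydroxy-6-[(1S,2R,3R,6R)-3-(6-methoxy-3,5-dimethyl-4-oxo-4H-pyran-2-yl)-1,3,5-trimethyl-7-oxabicyclo[4.1.0]hept-4-en-2-yl]-4-methylhept-6-en-3-one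
Conditions: m-CPBA (1.05 equiv), NaHCO3, CH2Cl2, −20 °C
Reagents that add atoms: 3-chloroperoxybenzoic acid, OOC(=O)c1cccc(Cl)c1
Why: Prilezhaev epoxidation should take the trisubstituted ring alkene remote from the quaternary carbon (the other ring alkene is flanked on both faces by methyl and pyranone, and the exocyclic 1,1-disubstituted alkene is less nucleophilic), from the face anti to the side chain on the adjacent CH, which sets the two oxirane stereocentres.

## Compound list

1 | dimethyl 3-oxopentanedioate | COC(=O)CC(=O)CC(=O)OC | starting material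
2 | dimethyl 2,4-dimethyl-3-oxopentanedioate (diastereomer mixture) | COC(=O)C(C)C(=O)C(C)C(=O)OC | intermediate
3 | 2,6-dimethoxy-3,5-dimethyl-4H-pyran-4-one | COc1oc(OC)c(C)c(=O)c1C | intermediate
4 | but-2-yn-1-ol | CC#CCO | starting material
5 | sodium 2,2-bis(2-methoxyethoxy)-3-methyl-2,5-dihydro-1,2-oxaluminol-2-uide (cyclic alkenylaluminate) | CC1=CCO[Al-]1(OCCOC)OCCOC.[Na+] | intermediate
6 | (Z)-3-iodobut-2-en-1-ol | C/C(I)=C/CO | intermediate
7 | tert-butyl{[(Z)-3-iodobut-2-en-1-yl]oxy}dimethylsilane | C/C(I)=C/CO[Si](C)(C)C(C)(C)C | intermediate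
8 | [(E)-4-(tert-butyldimethylsilyloxy)but-2-en-2-yl]lithium (lithium cis to CH2O) | C/C([Li])=C/CO[Si](C)(C)C(C)(C)C | intermediate
9 | 2-[(Z)-4-(tert-butyldimethylsilyloxy)but-2-en-2-yl]-6-methoxy-3,5-dimethyl-4H-pyran-4-one | C/C(=C/CO[Si](C)(C)C(C)(C)C)c1oc(OC)c(C)c(=O)c1C | intermediate
10 | 2-[(Z)-4-hydroxybut-2-en-2-yl]-6-methoxy-3,5-dimethyl-4H-pyran-4-one | C/C(=C/CO)c1oc(OC)c(C)c(=O)c1C | intermediate
11 | (Z)-3-(6-methoxy-3,5-dimethyl-4-oxo-4H-pyran-2-yl)but-2-enal | C/C(=C/C=O)c1oc(OC)c(C)c(=O)c1C | intermediate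
12 | (Z)-3-(6-methoxy-3,5-dimethyl-4-oxo-4H-pyran-2-yl)but-2-enoic acid | C/C(=C/C(=O)O)c1oc(OC)c(C)c(=O)c1C | intermediate
13 | bornane-10,2-sultam [2,10-camphorsultam] (one enantiomer; sultam stereocentres left unspecified in the SMILES of 13, 15, 20 and 21) | CC1(C)C2CCC13CS(=O)(=O)NC3C2 | starting material
14 | (Z)-3-(6-methoxy-3,5-dimethyl-4-oxo-4H-pyran-2-yl)but-2-enoyl chloride | C/C(=C/C(=O)Cl)c1oc(OC)c(C)c(=O)c1C | intermediate
15 | N-[(Z)-3-(6-methoxy-3,5-dimethyl-4-oxo-4H-pyran-2-yl)but-2-enoyl]bornane-10,2-sultam | CC1(C)C2CCC13CS(=O)(=O)N(C3C2)C(=O)/C=C(/C)c1oc(OC)c(C)c(=O)c1C | intermediate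
16 | (E)-3-ethoxy-2-methylprop-2-enal | CCO/C=C(\C)C=O | starting material
17 | ethyl 2-[bis(2,2,2-trifluoroethoxy)phosphoryl]propanoate | CCOC(=O)C(C)P(=O)(OCC(F)(F)F)OCC(F)(F)F | starting material
18 | ethyl (2Z,4E)-5-ethoxy-2,4-dimethylpenta-2,4-dienoate | CCO/C=C(\C)/C=C(/C)C(=O)OCC | intermediate
19 | 3,5-dimethyl-2H-pyran-2-one | Cc1coc(=O)c(C)c1 | intermediate
20 | endo bridged lactone: sultam imide of 4,6,7-trimethyl-6-(6-methoxy-3,5-dimethyl-4-oxo-4H-pyran-2-yl)-3-oxo-2-oxabicyclo[2.2.2]oct-7-ene-5-carboxylic acid; acyl and pyranone cis and syn to the C7=C8 bridge, C5 and C6 configured as in 21 (the exo isomer converges) | CC1(C)C2CCC13CS(=O)(=O)N(C3C2)C(=O)[C@H]1[C@@]2(C)C=C(C)[C@H](OC2=O)[C@@]1(C)c1oc(OC)c(C)c(=O)c1C | intermediate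
21 | N-{[(1S,6R)-6-(6-methoxy-3,5-dimethyl-4-oxo-4H-pyran-2-yl)-2,4,6-trimethylcyclohexa-2,4-dien-1-yl]carbonyl}bornane-10,2-sultam (acyl and pyranone cis) | CC1(C)C2CCC13CS(=O)(=O)N(C3C2)C(=O)[C@H]1C(C)=CC(C)=C[C@@]1(C)c1oc(OC)c(C)c(=O)c1C | intermediate
22 | (1S,6R)-N-methoxy-6-(6-methoxy-3,5-dimethyl-4-oxo-4H-pyran-2-yl)-N,2,4,6-tetramethylcyclohexa-2,4-diene-1-carboxamide | CON(C)C(=O)[C@H]1C(C)=CC(C)=C[C@@]1(C)c1oc(OC)c(C)c(=O)c1C | intermediate
23 | 1-[(1S,6R)-6-(6-methoxy-3,5-dimethyl-4-oxo-4H-pyran-2-yl)-2,4,6-trimethylcyclohexa-2,4-dien-1-yl]ethan-1-one | CC(=O)[C@H]1C(C)=CC(C)=C[C@@]1(C)c1oc(OC)c(C)c(=O)c1C | intermediate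
24 | potassium 1-[(1S,6R)-6-(6-methoxy-3,5-dimethyl-4-oxo-4H-pyran-2-yl)-2,4,6-trimethylcyclohexa-2,4-dien-1-yl]ethen-1-olate | [K+].[O-]C(=C)[C@H]1C(C)=CC(C)=C[C@@]1(C)c1oc(OC)c(C)c(=O)c1C | intermediate
25 | 1-[(1S,6R)-6-(6-methoxy-3,5-dimethyl-4-oxo-4H-pyran-2-yl)-2,4,6-trimethylcyclohexa-2,4-dien-1-yl]ethenyl trifluoromethanesulfonate | C=C(OS(=O)(=O)C(F)(F)F)[C@H]1C(C)=CC(C)=C[C@@]1(C)c1oc(OC)c(C)c(=O)c1C | intermediate
26 | 2-[(1S,6R)-6-(6-methoxy-3,5-dimethyl-4-oxo-4H-pyran-2-yl)-2,4,6-trimethylcyclohexa-2,4-dien-1-yl]prop-2-enal | C=C(C=O)[C@H]1C(C)=CC(C)=C[C@@]1(C)c1oc(OC)c(C)c(=O)c1C | intermediate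
27 | pentan-3-one | CCC(=O)CC | starting material
28 | (Z)-pent-2-en-3-yl diisopinocampheylborinate (methyl cis to O–B; isopinocampheyl groups from (−)-α-pinene) | C/C=C(/CC)OB([C@H]1C[C@H]2C[C@@H]([C@@H]1C)C2(C)C)[C@H]1C[C@H]2C[C@@H]([C@@H]1C)C2(C)C | intermediate
29 | (4R,5R)-5-hydroxy-6-[(1R,6R)-6-(6-methoxy-3,5-dimethyl-4-oxo-4H-pyran-2-yl)-2,4,6-trimethylcyclohexa-2,4-dien-1-yl]-4-methylhept-6-en-3-one | C=C([C@H](O)[C@@H](C)C(=O)CC)[C@H]1C(C)=CC(C)=C[C@@]1(C)c1oc(OC)c(C)c(=O)c1C | intermediate
30 | CNP0233636.2, (4R,5R)-5-hydroxy-6-[(1S,2R,3R,6R)-3-(6-methoxy-3,5-dimethyl-4-oxo-4H-pyran-2-yl)-1,3,5-trimethyl-7-oxabicyclo[4.1.0]hept-4-en-2-yl]-4-methylhept-6-en-3-one | C=C([C@H](O)[C@@H](C)C(=O)CC)[C@H]1[C@]2(C)O[C@@H]2C(C)=C[C@@]1(C)c1oc(OC)c(C)c(=O)c1C | target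

## Step count and risks

Total step count: 17. Longest linear sequence: 13 steps (1 → 2 → 3 → 9 → 10 → 12 → 15 → 21 → 22 → 23 → 25 → 26 → 29 → 30).

Steps most likely to fail:

Step 11. The β,β-disubstituted enoyl unit may be too unreactive toward the reluctant 2-pyranone diene. The facial bias of the sultam may erode at 150 °C, and the Z-alkene may equilibrate before it reacts. The fallback sets out from F8, made from 12 and (2S)-bornane-10,2-sultam [(+)-2,10-camphorsultam] under the conditions of step 8, and uses a reactive acyclic diene at low temperature. Cycloaddition of F8 with (E)-2-methylpenta-1,3-diene promoted by EtAlCl2 (CH2Cl2, −78 to −20 °C; the chelated sultam directs the diene to the Cα-si face, and the diene methyl groups direct the same regiochemistry) should give the cyclohexene F1. Addition of Br2 (CH2Cl2, −78 °C) should give the trans-dibromide F2, and double dehydrobromination with DBU (toluene, 80 °C) should give the cyclohexadiene F9, so the route is rejoined at 22 by the transamidation of step 12.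

Step 14. Deprotonation may occur at the ring CH (α to the ketone and allylic) instead of at the methyl group, leading to loss of configuration or migration of the diene into conjugation. The fallback sets out from 22 and avoids ketone enolate chemistry. Reduction with i-Bu2AlH (THF, −78 °C) should give the aldehyde F3. Wittig reaction with MeOCH2PPh3Cl/KN(SiMe3)2 should give the enol ether F4, and hydrolysis with aqueous oxalic acid should give the homologous aldehyde F5. Mannich methylenation with CH2=NMe2+ I− and Et3N passes through the Mannich base F6, which eliminates dimethylamine to give the enal, so the route is rejoined at 26.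

Step 17. The exocyclic alkene may compete through hydroxyl-directed epoxidation, the second ring alkene may be over-oxidised, and face selectivity may be incomplete with the free β-hydroxy ketone present. The fallback sets out from 26 and changes the order of events. Buffered m-CPBA epoxidation at the enal stage (the enal alkene is electron-poor and no hydroxyl is present) should give the epoxy enal F7. The boron aldol reaction of step 16 with 28 then forms the side chain last, so the route is rejoined at 30.

## Further compounds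

F1 | step 11 | N-{[2,4,6-trimethyl-6-(6-methoxy-3,5-dimethyl-4-oxo-4H-pyran-2-yl)cyclohex-3-en-1-yl]carbonyl}-(2S)-bornane-10,2-sultam (C1 and C6 as in 21, 2-methyl cis to the carbonyl group) | CC1(C)[C@H]2CC[C@@]13CS(=O)(=O)N([C@H]3C2)C(=O)[C@H]1[C@@H](C)C=C(C)C[C@@]1(C)c1oc(OC)c(C)c(=O)c1C
F2 | step 11 | trans-3,4-dibromide of F1 (3,4-dibromo-2,4,6-trimethylcyclohexane core, one trans diastereomer drawn) | CC1(C)[C@H]2CC[C@@]13CS(=O)(=O)N([C@H]3C2)C(=O)[C@H]1[C@@H](C)[C@H](Br)[C@@](C)(Br)C[C@@]1(C)c1oc(OC)c(C)c(=O)c1C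
F3 | step 14 | (1S,6R)-6-(6-methoxy-3,5-dimethyl-4-oxo-4H-pyran-2-yl)-2,4,6-trimethylcyclohexa-2,4-diene-1-carbaldehyde | O=C[C@H]1C(C)=CC(C)=C[C@@]1(C)c1oc(OC)c(C)c(=O)c1C
F4 | step 14 | 2-[(1R,6S)-6-(2-methoxyethenyl)-1,3,5-trimethylcyclohexa-2,4-dien-1-yl]-6-methoxy-3,5-dimethyl-4H-pyran-4-one (E isomer drawn, E/Z mixture expected) | CO/C=C/[C@H]1C(C)=CC(C)=C[C@@]1(C)c1oc(OC)c(C)c(=O)c1C
F5 | step 14 | 2-[(1S,6R)-6-(6-methoxy-3,5-dimethyl-4-oxo-4H-pyran-2-yl)-2,4,6-trimethylcyclohexa-2,4-dien-1-yl]acetaldehyde | O=CC[C@H]1C(C)=CC(C)=C[C@@]1(C)c1oc(OC)c(C)c(=O)c1C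
F6 | step 14 | 3-(dimethylamino)-2-[(1S,6R)-6-(6-methoxy-3,5-dimethyl-4-oxo-4H-pyran-2-yl)-2,4,6-trimethylcyclohexa-2,4-dien-1-yl]propanal (Mannich base, epimer mixture at C2, not isolated) | CN(C)CC(C=O)[C@H]1C(C)=CC(C)=C[C@@]1(C)c1oc(OC)c(C)c(=O)c1C
F7 | step 17 | 2-[(1S,2S,3R,6R)-3-(6-methoxy-3,5-dimethyl-4-oxo-4H-pyran-2-yl)-1,3,5-trimethyl-7-oxabicyclo[4.1.0]hept-4-en-2-yl]prop-2-enal | C=C(C=O)[C@H]1[C@]2(C)O[C@@H]2C(C)=C[C@@]1(C)c1oc(OC)c(C)c(=O)c1C
F8 | step 11 | N-[(Z)-3-(6-methoxy-3,5-dimethyl-4-oxo-4H-pyran-2-yl)but-2-enoyl]-(2S)-bornane-10,2-sultam | CC1(C)[C@H]2CC[C@@]13CS(=O)(=O)N([C@H]3C2)C(=O)/C=C(/C)c1oc(OC)c(C)c(=O)c1C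
F9 | step 11 | N-{[(1S,6R)-6-(6-methoxy-3,5-dimethyl-4-oxo-4H-pyran-2-yl)-2,4,6-trimethylcyclohexa-2,4-dien-1-yl]carbonyl}-(2S)-bornane-10,2-sultam (acyl and pyranone cis) | CC1(C)[C@H]2CC[C@@]13CS(=O)(=O)N([C@H]3C2)C(=O)[C@H]1C(C)=CC(C)=C[C@@]1(C)c1oc(OC)c(C)c(=O)c1C
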